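The route rests on cutting the C2=C3 alkene of ring A, the cyclohex-2-ene-1,4-dione Ca(prenyl)–C1(=O)–C2H=C3H–C4(=O)–Cb. The key step couples two identical one-carbon arms: an iridium carbene formed from one β-keto sulfoxonium ylide is captured by the other ylide carbon, DMSO leaves, and ring A appears at its final oxidation level with the Z-alkene. It exploits that C1 and C4 sit on the vicinal, non-enolisable quaternary carbons Ca (one-carbon bridge) and Cb (bridgehead) of a rigid benzobicyclo[3.2.1]octadiene, which holds them gauche. The precursor is this tricyclic core, built by organocatalytic Michael/aldol annulation and a Heck closure, carrying two C(=O)CH=S(O)Me2 groups.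

Key step: step 9

Remark: ring A = enedione, ring B = methylcyclohexene, ring C = five-membered ring, ring D = arene. Ca carries the prenyl group, Cb the aryl and vinyl carbons, and Cc is the benzylic CH. Compound 8 is an epimerisable β-keto ester, so its ester-bearing carbon is drawn without configuration until step 4 fixes it.

Step 1
Reactants: 1 2-bromo-1,4-dimethoxybenzene
Product: 3 2-bromo-3,6-dimethoxybenzaldehyde, via aryllithium 2 (not isolated)
Conditions: LiN(i-Pr)2, THF, −78 °C; DMF, −78 °C to rt; H2O
Reagents that add atoms: N,N-dimethylformamide, CN(C)C=O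
Why: Directed ortho-lithiation and formylation: the proton flanked by Br and OMe is the most acidic, the amide base removes it at −78 °C without bromine–lithium exchange, and no stereocenter is formed.

Step 2
Reactants: 3 2-bromo-3,6-dimethoxybenzaldehyde; 4 (triphenylphosphoranylidene)acetaldehyde
Product: 5 (E)-3-(2-bromo-3,6-dimethoxyphenyl)prop-2-enal
Conditions: toluene, 80 °C
Reagents that add atoms: none
Why: Wittig olefination with a stabilised ylide should give the (E)-enal selectively, and no stereocenter is formed.

Step 3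
Reactants: 5 (E)-3-(2-bromo-3,6-dimethoxyphenyl)prop-2-enal; 6 methyl acetoacetate
Product: 8 methyl (6S)-6-(2-bromo-3,6-dimethoxyphenyl)-2-oxocyclohex-3-ene-1-carboxylate, via Michael adduct 7 (not isolated)
Conditions: (R)-α,α-diphenylprolinol trimethylsilyl ether (10 mol %), PhCO2H (10 mol %), toluene, rt; then TsOH·H2O (20 mol %), 60 °C
Reagents that add atoms: none
Why: Iminium-catalysed asymmetric Michael addition followed by acid-promoted intramolecular aldol condensation closes ring B; the CPh2(OSiMe3) group of the (R)-catalyst shields one face of the E-iminium ion, so the β-keto ester adds to the open face and sets Cc as (S).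

Step 4
Reactants: 8 methyl (6S)-6-(2-bromo-3,6-dimethoxyphenyl)-2-oxocyclohex-3-ene-1-carboxylate; 9 prenyl bromide
Product: 10 methyl (1S,6S)-6-(2-bromo-3,6-dimethoxyphenyl)-1-(3-methylbut-2-enyl)-2-oxocyclohex-3-ene-1-carboxylate
Conditions: Cs2CO3, MeCN, 0 °C to rt
Reagents that add atoms: none
Why: C-alkylation (SN2) of a cyclic β-keto ester enolate: the bromide approaches anti to the neighbouring aryl group, which sets quaternary Ca with prenyl trans and CO2Me cis to the arene.

Step 5
Reactants: 10 methyl (1S,6S)-6-(2-bromo-3,6-dimethoxyphenyl)-1-(3-methylbut-2-enyl)-2-oxocyclohex-3-ene-1-carboxylate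
Product: 12 methyl (1S,4S,6S)-6-(2-bromo-3,6-dimethoxyphenyl)-4-methyl-1-(3-methylbut-2-enyl)-2-(trifluoromethylsulfonyloxy)cyclohex-2-ene-1-carboxylate, via lithium enolate 11 (not isolated)
Conditions: MeLi (2 equiv), CuI, Et2O, 0 °C; 10, −78 °C; PhNTf2, THF, −78 °C to rt
Reagents that add atoms: lithium dimethylcuprate, [Li+].C[Cu-]C; N-phenylbis(trifluoromethanesulfonimide), O=S(=O)(N(c1ccccc1)S(=O)(=O)C(F)(F)F)C(F)(F)F
Why: Cuprate conjugate addition with regiospecific O-triflation of the resulting enolate: axial attack anti to the equatorial C6 aryl group puts the methyl trans to the arene, so that the C4–H lies on the arene face as step 7 requires.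

Step 6
Reactants: 12 methyl (1S,4S,6S)-6-(2-bromo-3,6-dimethoxyphenyl)-4-methyl-1-(3-methylbut-2-enyl)-2-(trifluoromethylsulfonyloxy)cyclohex-2-ene-1-carboxylate
Product: 13 dimethyl (1S,4S,6S)-6-(2-bromo-3,6-dimethoxyphenyl)-4-methyl-1-(3-methylbut-2-enyl)cyclohex-2-ene-1,2-dicarboxylate
Conditions: Pd(OAc)2 (5 mol %), PPh3 (10 mol %), CO (1 atm), MeOH, Et3N, DMF, rt
Reagents that add atoms: carbon monoxide, [C-]#[O+]; methanol, CO
Why: Palladium-catalysed alkoxycarbonylation of an enol triflate: zerovalent palladium inserts into the vinyl C–OTf bond far faster at rt than into the hindered, electron-rich aryl bromide, so the bromide is kept and no stereocenter changes.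

Step 7
Reactants: 13 dimethyl (1S,4S,6S)-6-(2-bromo-3,6-dimethoxyphenyl)-4-methyl-1-(3-methylbut-2-enyl)cyclohex-2-ene-1,2-dicarboxylate
Product: 14 dimethyl (5R,9R,10S)-1,4-dimethoxy-7-methyl-10-(3-methylbut-2-enyl)-8,9-dihydro-5H-5,9-methanobenzo[7]annulene-5,10-dicarboxylate
Conditions: Pd2(dba)3 (5 mol %), P(t-Bu)3·HBF4 (12 mol %), Cy2NMe, 1,4-dioxane, 100 °C
Reagents that add atoms: none
Why: Intramolecular Mizoroki–Heck reaction (5-exo-trig) closes ring C: in the trans-diaxial conformer the aryl–palladium bond lies over Cb and anti to the prenyl chain, syn-carbopalladation from the arene face sets quaternary Cb, and loss of the only syn β-hydrogen (C4–H from step 5) places the C=C(Me) alkene next to Cb.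

Step 8
Reactants: 14 dimethyl (5R,9R,10S)-1,4-dimethoxy-7-methyl-10-(3-methylbut-2-enyl)-8,9-dihydro-5H-5,9-methanobenzo[7]annulene-5,10-dicarboxylate
Product: 15 (5R,9R,10S)-5,10-bis[(dimethyl(oxo)-λ6-sulfanylidene)acetyl]-1,4-dimethoxy-7-methyl-10-(3-methylbut-2-enyl)-8,9-dihydro-5H-5,9-methanobenzo[7]annulene
Conditions: Me3S(O)I (6 equiv), KOt-Bu (6 equiv), THF, reflux; then 14, reflux
Reagents that add atoms: dimethylsulfoxonium methylide, C[S+](C)(=O)[CH2-]
Why: Acylation of the Corey–Chaykovsky ylide by esters (acyl substitution, then deprotonation by a second equivalent): both esters are non-enolisable, the stabilised product ylides resist further attack, and no stereocenter is touched.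

Step 9
Reactants: 15 (5R,9R,10S)-5,10-bis[(dimethyl(oxo)-λ6-sulfanylidene)acetyl]-1,4-dimethoxy-7-methyl-10-(3-methylbut-2-enyl)-8,9-dihydro-5H-5,9-methanobenzo[7]annulene
Product: 16 dimethyl ether of the target (ring A closed; Ca S, Cb R, Cc R)
Conditions: [Ir(cod)Cl]2 (5 mol %), ClCH2CH2Cl, 80 °C, slow addition of 15 (final 0.002 M)
Reagents that add atoms: none
Why: Proposed new method: monovalent iridium displaces DMSO from one ylide arm to give an electrophilic α-oxo iridium carbene, the nucleophilic carbon of the second ylide arm attacks it, and elimination of iridium and DMSO from the resulting β-sulfoxonium alkyl-iridium releases the C2=C3 alkene. The closest known reaction types are the copper- or rhodium-catalysed intramolecular carbene coupling of bis(α-diazoketones) to cycloalk-2-ene-1,4-diones, the ruthenium-catalysed cross-olefination of diazo compounds with sulfoxonium ylides, and iridium-catalysed carbene transfer from β-keto sulfoxonium ylides. Ring A is the only ring closed, by six-membered carbon–carbon bond formation between the two arm termini C2 and C3. No stereocenter is created, the Z geometry is imposed by the six-membered ring, and Ca, Cb and Cc carry no acidic hydrogen and cannot epimerise. The step needs ylide capture to outrun cyclopropanation of the prenyl and ring B alkenes, attack on the arene and intermolecular coupling; the ylide carbon is by far the best nucleophile present, the rigid bicycle holds the two arms gauche on Ca–Cb within bonding distance, and slow addition at high dilution suppresses oligomers. Either arm may become the carbene, because both pairings give the same product.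

Step 10
Reactants: 16 dimethyl ether of the target
Product: 18 target CNP0513322.1, via quinone 17 (not isolated)
Conditions: (NH4)2Ce(NO3)6, MeCN/H2O, 0 °C; then Na2S2O4, EtOAc/H2O, rt
Reagents that add atoms: water, O
Why: Oxidative demethylation of a hydroquinone dimethyl ether by tetravalent cerium gives the p-quinone, and dithionite then reduces this far more easily reduced quinone selectively, leaving the ring A enedione, both alkenes and all stereocenters untouched.

Compound list
1 | 2-bromo-1,4-dimethoxybenzene | COc1ccc(OC)c(Br)c1 | starting material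
2 | (2-bromo-3,6-dimethoxyphenyl)lithium | COc1ccc(OC)c(Br)c1[Li] | intermediate
3 | 2-bromo-3,6-dimethoxybenzaldehyde | O=Cc1c(OC)ccc(OC)c1Br | intermediate
4 | (triphenylphosphoranylidene)acetaldehyde | O=CC=P(c1ccccc1)(c1ccccc1)c1ccccc1 | starting material
5 | (E)-3-(2-bromo-3,6-dimethoxyphenyl)prop-2-enal | O=C/C=C/c1c(OC)ccc(OC)c1Br | intermediate
6 | methyl acetoacetate | CC(=O)CC(=O)OC | starting material
7 | methyl (3S)-2-acetyl-3-(2-bromo-3,6-dimethoxyphenyl)-5-oxopentanoate (C2 epimers) | COC(=O)C(C(C)=O)[C@H](CC=O)c1c(OC)ccc(OC)c1Br | intermediate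
8 | methyl (6S)-6-(2-bromo-3,6-dimethoxyphenyl)-2-oxocyclohex-3-ene-1-carboxylate (C1 epimerisable) | COC(=O)C1C(=O)C=CC[C@@H]1c1c(OC)ccc(OC)c1Br | intermediate
9 | prenyl bromide (1-bromo-3-methylbut-2-ene) | CC(C)=CCBr | starting material
10 | methyl (1S,6S)-6-(2-bromo-3,6-dimethoxyphenyl)-1-(3-methylbut-2-enyl)-2-oxocyclohex-3-ene-1-carboxylate | CC(C)=CC[C@@]1(C(=O)OC)C(=O)C=CC[C@@H]1c1c(OC)ccc(OC)c1Br | intermediate
11 | lithium enolate from methyl addition to 10 (methyl trans to aryl) | CC(C)=CC[C@@]1(C(=O)OC)C([O-])=C[C@@H](C)C[C@@H]1c1c(OC)ccc(OC)c1Br.[Li+] | intermediate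
12 | methyl (1S,4S,6S)-6-(2-bromo-3,6-dimethoxyphenyl)-4-methyl-1-(3-methylbut-2-enyl)-2-(trifluoromethylsulfonyloxy)cyclohex-2-ene-1-carboxylate | CC(C)=CC[C@@]1(C(=O)OC)C(OS(=O)(=O)C(F)(F)F)=C[C@@H](C)C[C@@H]1c1c(OC)ccc(OC)c1Br | intermediate
13 | dimethyl (1S,4S,6S)-6-(2-bromo-3,6-dimethoxyphenyl)-4-methyl-1-(3-methylbut-2-enyl)cyclohex-2-ene-1,2-dicarboxylate | CC(C)=CC[C@@]1(C(=O)OC)C(C(=O)OC)=C[C@@H](C)C[C@@H]1c1c(OC)ccc(OC)c1Br | intermediate
14 | dimethyl (5R,9R,10S)-1,4-dimethoxy-7-methyl-10-(3-methylbut-2-enyl)-8,9-dihydro-5H-5,9-methanobenzo[7]annulene-5,10-dicarboxylate | CC(C)=CC[C@@]1(C(=O)OC)[C@@]2(C(=O)OC)C=C(C)C[C@@H]1c1c(OC)ccc(OC)c12 | intermediate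
15 | (5R,9R,10S)-bis(β-keto sulfoxonium ylide) of the same core, C(=O)CH=S(O)Me2 at C5 and C10 | CC(C)=CC[C@@]1(C(=O)C=S(C)(C)=O)[C@@]2(C(=O)C=S(C)(C)=O)C=C(C)C[C@@H]1c1c(OC)ccc(OC)c12 | intermediate
16 | dimethyl ether of the target (Ca S, Cb R, Cc R) | CC(C)=CC[C@@]12C(=O)C=CC(=O)[C@@]13C=C(C)C[C@@H]2c1c(OC)ccc(OC)c13 | intermediate
17 | ring D p-quinone of the target | CC(C)=CC[C@@]12C(=O)C=CC(=O)[C@@]13C=C(C)C[C@@H]2C2=C3C(=O)C=CC2=O | intermediate
18 | CNP0513322.1 (Ca S, Cb R, Cc R) | CC(C)=CC[C@@]12C(=O)C=CC(=O)[C@@]13C=C(C)C[C@@H]2c1c(O)ccc(O)c13 | target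

Total steps: 10. Longest linear sequence: 10 steps (1 to 18).

Steps most likely to fail

1. Step 9 (proposed new method).
- What may go wrong: the iridium carbene may be diverted into cyclopropanation of the prenyl alkene, attack on the electron-rich arene or on the carbonyl oxygen of the partner arm, or intermolecular coupling. Carbene formation may also be slow at such hindered arms.
- Fallback (known chemistry, sets out from 14 and comes back at 16): reduction with LiAlH4 gives the diol F1. Swern oxidation gives the non-enolisable dialdehyde F2. Double addition of CH2=CHMgBr gives the bis(allylic alcohol) F3, whose carbinol epimers are inconsequential.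
- Ring-closing metathesis with the first-generation Grubbs catalyst RuCl2(PCy3)2(=CHPh) then closes ring A as the enediol F4. This catalyst engages only the monosubstituted alkenes and leaves the prenyl and ring B alkenes alone. Dess–Martin oxidation returns to 16.

2. Step 8.
- What may go wrong: acyl substitution at two neopentyl-type esters, one at a bridgehead beside an OMe group, may stall after the first arm. The mono-ylide may also close on the neighbouring ester in a Dieckmann-type side reaction.
- Fallback (sets out from 14 and comes back at 15): the esters are cleaved at the unhindered O–CH3 carbon by SN2 dealkylation (LiI, pyridine, reflux) to the diacid F5. (COCl)2 with catalytic DMF converts it into the bis(acid chloride) F6. This much stronger acylating agent reacts with excess dimethylsulfoxonium methylide at 0 °C.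

3. Step 7.
- What may go wrong: oxidative addition to the di-ortho-substituted, electron-rich bromide may be slow. Insertion into the prenyl alkene (6-exo) may compete from the diequatorial conformer. The new alkene may migrate by re-addition of palladium hydride.
- Fallback (sets out from 13 and comes back at 14): the Cb–aryl bond is made by enolate cross-coupling instead of carbopalladation. γ-Deprotonation of 13 with LiN(i-Pr)2 and kinetic α-protonation give the deconjugated β,γ-unsaturated diester F7.
- Intramolecular palladium-catalysed α-arylation of its ester enolate (LiN(SiMe3)2, Pd(dba)2, P(t-Bu)3, toluene, 60 °C) then closes ring C with the alkene already in place.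

Further compounds
F1 | step 9 | 5,10-bis(hydroxymethyl) analogue of 14 (diol) | CC(C)=CC[C@@]1(CO)[C@@]2(CO)C=C(C)C[C@@H]1c1c(OC)ccc(OC)c12
F2 | step 9 | 5,10-dicarbaldehyde analogue of 14 | CC(C)=CC[C@@]1(C=O)[C@@]2(C=O)C=C(C)C[C@@H]1c1c(OC)ccc(OC)c12
F3 | step 9 | 5,10-bis(1-hydroxyprop-2-enyl) analogue of 14 (carbinol epimers) | CC(C)=CC[C@@]1(C(O)C=C)[C@@]2(C(O)C=C)C=C(C)C[C@@H]1c1c(OC)ccc(OC)c12
F4 | step 9 | ring A cyclohex-2-ene-1,4-diol analogue of 16 (carbinol epimers) | CC(C)=CC[C@@]12C(O)C=CC(O)[C@@]13C=C(C)C[C@@H]2c1c(OC)ccc(OC)c13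
F5 | step 8 | 5,10-dicarboxylic acid from 14 | CC(C)=CC[C@@]1(C(=O)O)[C@@]2(C(=O)O)C=C(C)C[C@@H]1c1c(OC)ccc(OC)c12
F6 | step 8 | 5,10-bis(acid chloride) from F5 | CC(C)=CC[C@@]1(C(=O)Cl)[C@@]2(C(=O)Cl)C=C(C)C[C@@H]1c1c(OC)ccc(OC)c12
F7 | step 7 | dimethyl (1S,6S)-6-(2-bromo-3,6-dimethoxyphenyl)-4-methyl-1-(3-methylbut-2-enyl)cyclohex-3-ene-1,2-dicarboxylate (C2 epimers) | CC(C)=CC[C@@]1(C(=O)OC)C(C(=O)OC)C=C(C)C[C@@H]1c1c(OC)ccc(OC)c1Br
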